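## Structural features

The target is a cedrane-type sesquiterpenoid core whose C10 oxygen is acylated by (Z)-16-hydroxyhexadec-9-enoic acid. In the numbering used here, C1 is the quaternary carbon common to rings A, B and C, C2 bears CHO, C5 is the ring-fusion CH, C6 bears CH3 and CH2OH, C7 is the bridgehead CH, C8 bears CO2H and is doubly bonded to C9, C10 bears the acyloxy group and C11 is the bridging CH2. Ring A (C1–C11–C7–C6–C5) and ring B (C1–C11–C7–C8–C9–C10) make up a bicyclo[3.2.1]oct-2-ene, and ring C (C1–C2–C3–C4–C5) is fused to it along C1–C5. Five of the six stereocentres (C10, C1, C2, C5, C6) are contiguous and the sixth, C7, is tied to them through the bridge; C1 and C6 are all-carbon quaternary centres on either side of C5. The hydroxymethyl group on C6 and the hydrogen on C5 lie on the face of the C11 bridge, the C6 methyl group and C4 lie under the C8–C10 bridge, and the C10 oxygen and the formyl carbon on C2 are on the same side, close enough to be joined in a five-membered lactone. Fragile elements are the C2 aldehyde with its epimerisable α-hydrogen, the allylic C10 ester (no hydroxide or hydride once it is in place), the isolated Z-alkene (no hydrogenation after it is introduced) and four one-carbon oxygenated groups at four oxidation levels. The real difficulty is the pair of quaternary carbons flanking C5 together with the control of C2 on an open arm next to C1. The key step exploits the position of C5 between the two quaternary carbons: as an alkyne carbon on C1 it is attacked by an enol ether carbon C6 held on C7, so that ring A closes with creation of C6 and C5 stays trigonal for ring C closure and a late, face-selective hydrogenation.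

## Logic of the disconnections

41 ⇒ 40. No skeletal bond is cut. The acid is masked as a tert-butyl ester, both primary alcohols as silyl ethers and the C2 aldehyde as an N,N-dimethylhydrazone, so that one aqueous acid treatment releases everything. The C10 ester rules out hydroxide and hydride at this stage and the Z-alkene rules out hydrogenolysis. The forward step must not ionise the allylic C10 ester or epimerise C2.

40 ⇒ 31 + 38. The acyl–oxygen bond at C10 is cut, which removes the whole C16 chain. The forward step must acylate a hindered secondary allylic hydroxyl next to quaternary C1, so every other hydroxyl has to be blocked and C2 must not be a free aldehyde.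

38 ⇒ 33 + 34 (through 37), and 33 ⇒ 32. The Z-alkene is traced to an alkyne and the alkyne to a C(sp)–C(sp3) bond between chain carbons 8 and 9. Two eight-carbon pieces result. The demands are a clean acetylide alkylation in the presence of a carboxylate and a syn semi-hydrogenation.

31 ⇒ 29 (through 30). The C10 hydroxyl and the C2 hydrazone carbon are reconnected as a γ-lactone. This is the one deliberate departure from the most literal precursor design, a C10 silyl ether with an open-chain C2 dimethyl acetal. The lactone keeps acetal oxygens away from the gold-activated alkyne, saves two protecting groups, and is the template that later fixes C10 and C2. Forward, the lactone must be reduced to the lactol without touching the enoate, and the lactol must be opened so that only the C10 hydroxyl is freed.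

29 ⇒ 26 (through 28 and 27). The C5–H bond is cut back to a C4=C5 alkene and the C6 hydroxymethyl group to the aldehyde. This removes the C5 stereocentre. The forward step must deliver hydrogen to the C11 face of C5, which the C6 hydroxymethyl group on that face can direct.

26 ⇒ 25. The C4=C5 alkene is cut as a metathesis retron, opening ring C to a C5 methylene and a C2 allyl group. The forward step must close a cyclopentene at a methylene lying between two quaternary carbons.

25 ⇒ 24 (key step). The C5–C6 bond is cut. Ring A opens to ring B carrying an ethynyl group on C1 and a silyl enol ether arm on C7. One ring and one quaternary stereocentre disappear. Forward, the closure must be 5-exo-dig with the C6 methyl turned toward the C8 bridge, and ethynyl and arm must be cis on ring B.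

24 ⇒ 21 (through 23 and 22), and 21 ⇒ 19 + 20. The enol ether is traced to an aldehyde and then to a protected primary alcohol. The C2–C3 bond is cut, so the allyl group comes from 20. C2 is then set on a rigid cis-fused lactone. An SN2 reaction of a C1 enolate with a secondary α-alkoxy halide, which an open-chain C2 arm would need, is avoided. The demand is attack on the lactone enolate from the face of the ethynyl group.

19 ⇒ 16 (through 18 and 17). The ethynyl group is traced to a 2-oxoethyl group, the C10–O bond of the lactone is cut, and the alkene is moved back from C8=C9 to C9=C10. The forward lactonisation can only be cis, which fixes C10.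

16 ⇒ 13 + 14. The C1–C5 bond is cut as a Claisen retron. The quaternary centre C1 becomes a trisubstituted alkene carbon and its configuration is traced to the C9 carbinol. The demand is suprafacial transfer from a C9 oxygen that is cis to the C7 arm.

13 ⇒ 9 + 10 (through 12 and 11). The C9 carbinol is traced to a ketone and the C1–C2 bond is cut as a cross-coupling. The demand is 1,2-reduction with the hydroxyl cis to the C7 arm.

9 ⇒ 7 (through 8). The enol triflate is traced to a 1,3-dione and the C9–C10 bond is cut as a Dieckmann retron, opening ring B. The demand is regioselective sulfonylation at the C1 oxygen.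

7 ⇒ 5 + 6. The C7–C8 bond is cut as a Michael retron. This is the only step that must create absolute configuration.

5 ⇒ 3 + 4, and 3 ⇒ 2 ⇒ 1. The C11=C7 alkene is cut (Wittig). The arm carbon comes from a commercial hydroxy ester; its configuration is later erased.

## Other disconnections considered

Alternative 1: The cut is at C7–C8 and C1–C10, so ring B of the tricyclic diene ester A3 is made from the achiral bicyclic cyclopentadiene A1 and tert-butyl 2-diazobut-3-enoate A2. In the forward step a chiral dirhodium tetracarboxylate forms the vinylcarbenoid, which cyclopropanates the less substituted C6=C7 alkene of A1; Cope rearrangement of the cis-divinylcyclopropane then gives A3.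
- In its favour: one catalytic enantioselective event builds ring B, the bridged bicycle, quaternary C1 and C7, and places the ester on C8 with C8=C9 in position. In steps needed to reach the tricyclic carbon skeleton it is clearly better than the chosen plan.
- Against it here: A3 has no oxygen at C10. C6 is trigonal in a tetrasubstituted C5=C6 alkene, which would need hydrogen at C5 and a hydroxymethyl group at C6 on defined faces. The C2 ketal still has to be homologated to CHO with control. A1 is prone to 1,5-hydrogen shifts and dimerisation.
- Comparison: the pericyclic cascade is at least the equal of the gold step in stereospecificity at C1 and C7. The chosen plan, however, makes C6 in the ring-forming step and leaves C5 as a simple alkene, which are the two carbons Alternative 1 leaves open. The step advantage is therefore expected to be spent on late redox and C–C chemistry.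

Alternative 2: The cut is at C7–C11 and C8–C1 of the bicyclo[2.1.1]hexane A5, which goes back to the ring C methylenecyclopentane A4 carrying a C7=C8 dienoate on C6. In the forward step triplet sensitisation of the dienoate gives first the C7–C11 bond (five-membered ring, crossed sense) and then C8–C1. A later vinylcyclobutane ring expansion would exchange C1–C8 for C1–C10.
- In its favour: C6 and C5 are already set in A4, so no late hydrogenation at C5 is needed. On that point it is better than the chosen plan. The step is redox-neutral and forms two C–C bonds.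
- Against it here: A4 needs an open-chain quaternary stereocentre C6 next to C5. Facial control of the cycloaddition rests on remote centres. E/Z isomerisation of the triplet dienoate competes. The ring expansion passes through a diradical and ends with C10 as CH2, so the C10 oxygen would again have to be introduced late.
- Comparison: structurally it solves C5 and C6 early but postpones C10 and the ring B oxidation pattern. The gold closure is a polar, catalyst-controlled 5-exo-dig process, with less strain to manage than a bicyclo[2.1.1]hexane relay. Overall step count is not expected to be lower.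

Alternative 3: The cut is at C9–C10 of the tricyclic alcohol A7, which goes back to the diquinane aldehyde A6 bearing a β-sulfonyl acrylate on C7. In the forward step SmI2 (divalent samarium) converts the C10 aldehyde into a ketyl that adds to C9; loss of sulfinate restores C8=C9.
- In its favour: ring B is formed last with exactly the right oxidation pattern (C10–OH and the C8=C9 enoate). In this it equals the chosen plan, and it is better in that no metathesis at a hindered alkene is required. What remains afterwards (C4=C5 hydrogenation, esterification) is the same as in the chosen plan.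
- Against it here: both quaternary carbons, C2 and C7 must already be present in A6, so the hard problems move into a long precursor synthesis. The closure is 6-endo and slower than 5-exo alternatives. The C10 configuration depends on the ketyl transition state. Excess reductant can attack the product enoate.
- Comparison: the chosen plan builds ring B first from simple materials with one catalytic asymmetric step and uses it as the template for rings A and C. Alternative 3 does the reverse and is judged longer overall.

Key step: step 16

Remark on the structures: the precursor and product of the key step were compared centre by centre with the target (C1, C2, C7, C10, and C6 in the product) and no configuration had to be corrected. The only change is the protecting-group layout (a C10–O/C2 lactone); the carbon skeleton and the bond formed are untouched.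

Assumption: in step 4 the enantiomer of the amine catalyst is chosen by its known facial preference so that C7 of 7 is (S). C6 is carried as one configuration only for convenience and is created anew in step 16.

Remark on notation: atom labels C1–C11 are those of the target; the SMILES strings carry the stereochemistry. TBS = tert-butyldimethylsilyl, TIPS = triisopropylsilyl.

## Route

Step 1
Reactants: 1 methyl (S)-3-hydroxy-2-methylpropanoate
Product: 2 methyl (S)-3-(tert-butyldimethylsilyloxy)-2-methylpropanoate
Conditions: tBuMe2SiCl, imidazole, DMF, 0 °C → rt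
Reagents that add atoms: tert-butyldimethylsilyl chloride, C[Si](C)(Cl)C(C)(C)C
Why: Imidazole-promoted silyl ether formation at the primary alcohol; no stereocentre is touched.

Step 2
Reactants: 2 methyl (S)-3-(tert-butyldimethylsilyloxy)-2-methylpropanoate
Product: 3 (S)-3-(tert-butyldimethylsilyloxy)-2-methylpropanal
Conditions: iBu2AlH (1.05 equiv), CH2Cl2, −78 °C; aqueous work-up
Reagents that add atoms: none
Why: Partial hydride reduction of the ester through the aluminium hemiacetal, which is stable at −78 °C and collapses on work-up; the α-centre is the future C6 and its configuration is immaterial.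

Step 3
Reactants: 3 (S)-3-(tert-butyldimethylsilyloxy)-2-methylpropanal; 4 1-(triphenyl-λ5-phosphanylidene)propan-2-one
Product: 5 (R,E)-6-(tert-butyldimethylsilyloxy)-5-methylhex-3-en-2-one
Conditions: CH2Cl2, 40 °C
Reagents that add atoms: none
Why: Wittig olefination with a stabilised ylide under neutral conditions should give the (E)-enone.

Step 4
Reactants: 5 (R,E)-6-(tert-butyldimethylsilyloxy)-5-methylhex-3-en-2-one; 6 tert-butyl methyl propanedioate
Product: 7 1-tert-butyl 3-methyl 2-[(2R,3S)-1-(tert-butyldimethylsilyloxy)-2-methyl-5-oxohexan-3-yl]propanedioate (both epimers at the malonate carbon)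
Conditions: 1-[(1R,2R)-2-aminocyclohexyl]-3-[3,5-bis(trifluoromethyl)phenyl]thiourea or its enantiomer (10 mol %), PhCO2H (10 mol %), toluene, rt
Reagents that add atoms: none
Why: Organocatalytic asymmetric Michael addition: the primary amine forms the iminium ion of the enone, the thiourea binds the malonate, and addition to one face of C7 sets this centre as (S); catalyst control is expected to override the weak bias of the neighbouring C6 centre.

Step 5
Reactants: 7 1-tert-butyl 3-methyl 2-[(2R,3S)-1-(tert-butyldimethylsilyloxy)-2-methyl-5-oxohexan-3-yl]propanedioate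
Product: 8 tert-butyl 6-[(R)-1-(tert-butyldimethylsilyloxy)propan-2-yl]-2,4-dioxocyclohexane-1-carboxylate (ring B dione; ester trans to the arm)
Conditions: KOtBu (2.2 equiv), tBuOH–THF, 0 °C → rt; then 1 M HCl
Reagents that add atoms: none
Why: Dieckmann-type (intramolecular Claisen) condensation: the methyl ketone enolate (C10) attacks the methyl ester (C9), the hindered tert-butyl ester does not compete, and formation of the stabilised dione enolate drives closure of ring B; low temperature limits retro-Michael erosion of C7.

Step 6
Reactants: 8 tert-butyl 6-[(R)-1-(tert-butyldimethylsilyloxy)propan-2-yl]-2,4-dioxocyclohexane-1-carboxylate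
Product: 9 tert-butyl 6-[(R)-1-(tert-butyldimethylsilyloxy)propan-2-yl]-2-oxo-4-(trifluoromethylsulfonyloxy)cyclohex-3-ene-1-carboxylate (C1 enol triflate)
Conditions: (CF3SO2)2O, Et3N, CH2Cl2, −78 °C
Reagents that add atoms: trifluoromethanesulfonic anhydride, O=S(=O)(OS(=O)(=O)C(F)(F)F)C(F)(F)F
Why: O-Sulfonylation of the dione enolate (enol triflate formation); the C1 oxygen is the less hindered and is not hydrogen-bonded to the C8 ester, so the triflate should form there.

Step 7
Reactants: 9 tert-butyl 6-[(R)-1-(tert-butyldimethylsilyloxy)propan-2-yl]-2-oxo-4-(trifluoromethylsulfonyloxy)cyclohex-3-ene-1-carboxylate; 10 tert-butyl bromoacetate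
Product: 12 tert-butyl 4-(2-tert-butoxy-2-oxoethyl)-6-[(R)-1-(tert-butyldimethylsilyloxy)propan-2-yl]-2-oxocyclohex-3-ene-1-carboxylate (ring B enone), via (2-tert-butoxy-2-oxoethyl)zinc bromide 11 (not isolated)
Conditions: Zn, Me3SiCl (cat.), THF, rt; then 9, Pd(PPh3)4 (5 mol %), THF, rt → 45 °C
Reagents that add atoms: none
Why: Negishi cross-coupling of a Reformatsky reagent with a β-triflyloxy enone; oxidative addition of zerovalent palladium into the activated C–O bond is easy, and the coupling attaches the C2 carbon chain to C1 while the C10=C1 alkene stays conjugated with the C9 ketone.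

Step 8
Reactants: 12 tert-butyl 4-(2-tert-butoxy-2-oxoethyl)-6-[(R)-1-(tert-butyldimethylsilyloxy)propan-2-yl]-2-oxocyclohex-3-ene-1-carboxylate
Product: 13 tert-butyl 4-(2-tert-butoxy-2-oxoethyl)-2-hydroxy-6-[(R)-1-(tert-butyldimethylsilyloxy)propan-2-yl]cyclohex-3-ene-1-carboxylate (C9–OH cis to the C7 arm; ester trans to both)
Conditions: NaBH4, CeCl3·7H2O, MeOH, −40 °C
Reagents that add atoms: none
Why: Luche 1,2-reduction; hydride is delivered pseudo-axially to the half-chair enone, as with other 5-substituted cyclohexenones, so the C9 hydroxyl should be equatorial and cis to the C7 arm (relay centre for step 9).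

Step 9
Reactants: 13 tert-butyl 4-(2-tert-butoxy-2-oxoethyl)-2-hydroxy-6-[(R)-1-(tert-butyldimethylsilyloxy)propan-2-yl]cyclohex-3-ene-1-carboxylate; 14 butyl vinyl ether
Product: 16 tert-butyl 4-(2-tert-butoxy-2-oxoethyl)-4-(2-oxoethyl)-6-[(R)-1-(tert-butyldimethylsilyloxy)propan-2-yl]cyclohex-2-ene-1-carboxylate (2-oxoethyl cis to the C7 arm), via C9 vinyl ether of the allylic alcohol 15 (not isolated)
Conditions: Pd(OCOCF3)2 (5 mol %), 4,7-diphenyl-1,10-phenanthroline (5 mol %), Et3N, neat 14, 75 °C; evaporation; o-xylene, 150 °C (sealed tube)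
Reagents that add atoms: none
Why: Transfer vinylation followed by Claisen rearrangement; the [3,3] shift is suprafacial, so the new C1–C5 bond forms on the face of the C9 oxygen, cis to the C7 arm, which creates quaternary C1 and moves the alkene to C9=C10.

Step 10
Reactants: 16 tert-butyl 4-(2-tert-butoxy-2-oxoethyl)-4-(2-oxoethyl)-6-[(R)-1-(tert-butyldimethylsilyloxy)propan-2-yl]cyclohex-2-ene-1-carboxylate
Product: 18 tert-butyl 2-oxo-3a-(2-oxoethyl)-5-[(R)-1-(tert-butyldimethylsilyloxy)propan-2-yl]-2,3,3a,4,5,7a-hexahydro-1-benzofuran-6-carboxylate (cis-fused lactone; C10–O trans to the 2-oxoethyl group), via cis-fused iodolactone 17 (not isolated)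
Conditions: I2, NaHCO3, MeCN, 0 °C → rt; then DBU, 0 °C → rt
Reagents that add atoms: none
Why: Iodolactonisation then E1cB elimination: the carbonyl oxygen of the tert-butyl ester on the C2 arm opens the iodonium ion 5-exo at C10 and loses the tert-butyl cation, which can only give the cis-fused lactone, so the C10 oxygen is set cis to the C2 arm and trans to the future ethynyl group; DBU then removes HI from the β-iodo ester to give the C8=C9 enoate.

Step 11
Reactants: 18 tert-butyl 2-oxo-3a-(2-oxoethyl)-5-[(R)-1-(tert-butyldimethylsilyloxy)propan-2-yl]-2,3,3a,4,5,7a-hexahydro-1-benzofuran-6-carboxylate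
Product: 19 tert-butyl 3a-ethynyl-2-oxo-5-[(R)-1-(tert-butyldimethylsilyloxy)propan-2-yl]-2,3,3a,4,5,7a-hexahydro-1-benzofuran-6-carboxylate
Conditions: C4F9SO2F, P2-Et phosphazene base, DMF, 0 °C → rt
Reagents that add atoms: none
Why: One-pot conversion of an enolisable aldehyde into a terminal alkyne through its alkenyl nonaflate and base-induced elimination; the phosphazene base is strong enough for the aldehyde and for the elimination but too weak to enolise the lactone or the ester.

Step 12
Reactants: 19 tert-butyl 3a-ethynyl-2-oxo-5-[(R)-1-(tert-butyldimethylsilyloxy)propan-2-yl]-2,3,3a,4,5,7a-hexahydro-1-benzofuran-6-carboxylate; 20 allyl bromide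
Product: 21 tert-butyl 3-allyl-3a-ethynyl-2-oxo-5-[(R)-1-(tert-butyldimethylsilyloxy)propan-2-yl]-2,3,3a,4,5,7a-hexahydro-1-benzofuran-6-carboxylate (allyl cis to ethynyl)
Conditions: LiN(iPr)2 (2.2 equiv), THF, −78 °C; 20, −78 → −40 °C; H2O
Reagents that add atoms: none
Why: Alkylation of a lactone enolate (the acetylide that also forms is inert to allyl bromide at low temperature and is re-protonated on work-up); the electrophile approaches C2 on the convex face of the cis-fused bicycle, syn to the slim ethynyl group and anti to ring carbon C11, which sets C2 with allyl cis to ethynyl.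

Step 13
Reactants: 21 tert-butyl 3-allyl-3a-ethynyl-2-oxo-5-[(R)-1-(tert-butyldimethylsilyloxy)propan-2-yl]-2,3,3a,4,5,7a-hexahydro-1-benzofuran-6-carboxylate
Product: 22 tert-butyl 3-allyl-3a-ethynyl-5-[(R)-1-hydroxypropan-2-yl]-2-oxo-2,3,3a,4,5,7a-hexahydro-1-benzofuran-6-carboxylate
Conditions: HF·pyridine, pyridine, THF, 0 °C → rt
Reagents that add atoms: none
Why: Fluoride cleavage of the primary silyl ether under buffered, non-basic conditions, so that the epimerisable C2 centre of the lactone is not exposed to base.

Step 14
Reactants: 22 tert-butyl 3-allyl-3a-ethynyl-5-[(R)-1-hydroxypropan-2-yl]-2-oxo-2,3,3a,4,5,7a-hexahydro-1-benzofuran-6-carboxylate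
Product: 23 tert-butyl 3-allyl-3a-ethynyl-2-oxo-5-(1-oxopropan-2-yl)-2,3,3a,4,5,7a-hexahydro-1-benzofuran-6-carboxylate
Conditions: Dess–Martin periodinane, CH2Cl2, 0 °C → rt
Reagents that add atoms: none
Why: Dess–Martin oxidation of the primary alcohol to the aldehyde under near-neutral conditions; epimerisation next to the new aldehyde does not matter.

Step 15
Reactants: 23 tert-butyl 3-allyl-3a-ethynyl-2-oxo-5-(1-oxopropan-2-yl)-2,3,3a,4,5,7a-hexahydro-1-benzofuran-6-carboxylate
Product: 24 tert-butyl 3-allyl-3a-ethynyl-2-oxo-5-[1-(triisopropylsilyloxy)prop-1-en-2-yl]-2,3,3a,4,5,7a-hexahydro-1-benzofuran-6-carboxylate (ring B alkynyl silyl enol ether; E/Z mixture)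
Conditions: iPr3SiOSO2CF3, Et3N, CH2Cl2, 0 °C → rt
Reagents that add atoms: triisopropylsilyl trifluoromethanesulfonate, CC(C)[Si](OS(=O)(=O)C(F)(F)F)(C(C)C)C(C)C
Why: Soft enolisation and O-silylation of the aldehyde (silyl triflate with amine base); the aldehyde is enolised far more readily than the lactone, and either enol ether geometry serves because both converge in step 16.

Step 16
Reactants: 24 tert-butyl 3-allyl-3a-ethynyl-2-oxo-5-[1-(triisopropylsilyloxy)prop-1-en-2-yl]-2,3,3a,4,5,7a-hexahydro-1-benzofuran-6-carboxylate
Product: 25 bicyclo[3.2.1]oct-2-ene lactone aldehyde with C5 methylene; C6 methyl (endo) and formyl (exo); C2 allyl; C8 tert-butyl ester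
Conditions: Ph3PAuCl (5 mol %), AgOSO2CF3 (5 mol %), CH2Cl2–H2O (10:1), rt
Reagents that add atoms: none
Why: Cationic monovalent gold (Ph3PAu+) π-activates the ethynyl group on C1; the silyl enol ether carbon C6 attacks the internal alkyne carbon C5 anti to gold, the oxocarbenium ion loses its silyl group to water and the vinylgold is protodeaurated, giving the C5 methylene and the C6 aldehyde. The closest known reaction type is the gold-catalysed carbocyclisation of silyl enol ethers onto alkynes (Conia-ene type). Ring A (C6–C7–C11–C1–C5) closes 5-exo-dig; the 6-endo alternative at the terminal carbon would give a bicyclo[2.2.2] bridge and is not expected for a terminal alkyne. The new stereocentre C6 is set by the face of the enol ether: the rotamer with the methyl group under the C8–C10 bridge and the bulky silyloxyvinyl unit on the open C11 side is preferred, which puts CHO exo and CH3 endo as in the target, while C1 and C7 fix the cis bridging. The step needs chemoselectivity against the allyl alkene (a 1,6-enyne partner) and against carbonyl oxygens: the enol ether is by far the strongest nucleophile and reaches C5 through a five-membered transition state, the lactone carbonyl could reach C5 only through a strained bridgehead oxocarbenium ion, and no acetal or free hydroxyl is present. Allylic 1,2-strain between the C8 ester and the C7 arm, together with the cis lactone, favours the half-chair of ring B in which ethynyl and arm are both pseudo-axial on the same face.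

Step 17
Reactants: 25 bicyclo[3.2.1]oct-2-ene lactone aldehyde with C5 methylene
Product: 26 tricyclic lactone aldehyde with C4=C5 alkene (rings A to C closed; C6 formyl)
Conditions: second-generation Hoveyda–Grubbs catalyst [(H2IMes)Cl2Ru=CH(2-iPrOC6H4), 10 mol %], toluene, 80 °C
Reagents that add atoms: none
Why: Ring-closing metathesis; the catalyst loads on the allyl group and closes onto the C5 methylene, which the lactone holds on the same face, releasing ethene and forming the C4=C5 cyclopentene (ring C).

Step 18
Reactants: 26 tricyclic lactone aldehyde with C4=C5 alkene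
Product: 27 tricyclic lactone with C6 hydroxymethyl and C4=C5 alkene
Conditions: NaBH4, MeOH, 0 °C
Reagents that add atoms: none
Why: Chemoselective borohydride reduction of the aldehyde; lactone, enoate and alkene are inert under these conditions.

Step 19
Reactants: 27 tricyclic lactone with C6 hydroxymethyl and C4=C5 alkene
Product: 28 saturated tricyclic hydroxy lactone (C5–H on the C11 face)
Conditions: H2 (1 atm), [Ir(cod)(PCy3)(py)]PF6 (10 mol %), CH2Cl2, rt
Reagents that add atoms: none
Why: Hydroxyl-directed homogeneous hydrogenation with cationic iridium; the C6 hydroxymethyl group on the C11 face binds the metal and hydrogen is delivered to that face of C4=C5, which sets C5 and folds ring C under the C8–C10 bridge; the electron-poor C8=C9 enoate is out of reach of the directing group.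

Step 20
Reactants: 28 saturated tricyclic hydroxy lactone
Product: 29 tricyclic lactone with C6 CH2OTBS
Conditions: tBuMe2SiOSO2CF3, 2,6-lutidine, CH2Cl2, 0 °C
Reagents that add atoms: tert-butyldimethylsilyl trifluoromethanesulfonate, C[Si](C)(OS(=O)(=O)C(F)(F)F)C(C)(C)C
Why: Silyl ether formation at the hindered primary alcohol with the reactive silyl triflate.

Step 21
Reactants: 29 tricyclic lactone with C6 CH2OTBS
Product: 30 tricyclic lactol (both anomers)
Conditions: iBu2AlH (1.1 equiv), CH2Cl2, −78 °C; aqueous work-up
Reagents that add atoms: none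
Why: Partial reduction of the γ-lactone to the lactol with one equivalent of hydride at −78 °C; the hindered conjugated tert-butyl ester is much less electrophilic.

Step 22
Reactants: 30 tricyclic lactol
Product: 31 C10 alcohol with C2 (E)-N,N-dimethylhydrazone (C6 CH2OTBS; C8 tert-butyl ester)
Conditions: Me2NNH2, MgSO4, EtOH, 40 °C
Reagents that add atoms: 1,1-dimethylhydrazine, CN(C)N
Why: Condensation of the hydrazine with the ring-opened hydroxy aldehyde tautomer of the lactol; this frees the C10 hydroxyl alone and stores C2 as an aldehyde equivalent that resists epimerisation.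

Step 23
Reactants: 32 oct-7-yn-1-ol
Product: 33 tert-butyldimethyl(oct-7-yn-1-yloxy)silane
Conditions: tBuMe2SiCl, imidazole, DMF, rt
Reagents that add atoms: tert-butyldimethylsilyl chloride, C[Si](C)(Cl)C(C)(C)C
Why: Silyl ether formation at the primary alcohol; the terminal alkyne is untouched.

Step 24
Reactants: 33 tert-butyldimethyl(oct-7-yn-1-yloxy)silane; 34 8-bromooctanoic acid
Product: 37 16-(tert-butyldimethylsilyloxy)hexadec-9-ynoic acid, via lithium 8-(tert-butyldimethylsilyloxy)oct-1-yn-1-ide 35 (not isolated), via sodium 8-bromooctanoate 36 (not isolated)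
Conditions: 33, nBuLi, THF, −78 °C; 34, NaH, THF, 0 °C; combine, DMPU, −78 °C → rt; then dilute HCl to pH 4
Reagents that add atoms: none
Why: SN2 alkylation of a lithium acetylide by a primary bromide; the acid is carried as its sodium carboxylate so that it does not quench the acetylide.

Step 25
Reactants: 37 16-(tert-butyldimethylsilyloxy)hexadec-9-ynoic acid
Product: 38 (Z)-16-(tert-butyldimethylsilyloxy)hexadec-9-enoic acid
Conditions: H2 (1 atm), Pd/CaCO3 poisoned with Pb(OAc)2, quinoline, EtOAc, rt
Reagents that add atoms: none
Why: Semi-hydrogenation of the alkyne over poisoned palladium (syn addition) gives the (Z)-alkene.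

Step 26
Reactants: 38 (Z)-16-(tert-butyldimethylsilyloxy)hexadec-9-enoic acid; 31 C10 alcohol with C2 N,N-dimethylhydrazone
Product: 40 fully protected C10 ester (C8 tert-butyl ester; C6 CH2OTBS; chain OTBS; C2 hydrazone), via mixed 2,4,6-trichlorobenzoic anhydride of the acid 39 (not isolated)
Conditions: 2,4,6-Cl3C6H2COCl, Et3N, THF, rt; then 31, 4-(dimethylamino)pyridine, toluene, rt → 40 °C
Reagents that add atoms: none
Why: Yamaguchi esterification; the mixed anhydride and the acyl-transfer catalyst acylate the hindered allylic C10 hydroxyl, the only free hydroxyl, and C10 keeps its configuration because its C–O bond is not broken.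

Step 27
Reactants: 40 fully protected C10 ester
Product: 41 target (C2 aldehyde; C6 hydroxymethyl; C8 acid; C10 (Z)-16-hydroxyhexadec-9-enoate)
Conditions: CF3CO2H–H2O–CH2Cl2, 0 °C → rt; NaHCO3 wash, re-acidify to pH 4
Reagents that add atoms: water, O
Why: Global acidolysis: the tert-butyl ester is cleaved by alkyl–oxygen fission, both silyl ethers by protodesilylation and the hydrazone by hydrolysis; the allylic C10 ester should survive because ionisation at C10 is disfavoured by the electron-poor enoate.

## Compound list

1 | methyl (S)-3-hydroxy-2-methylpropanoate | C[C@@H](CO)C(=O)OC | starting material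
2 | methyl (S)-3-(tert-butyldimethylsilyloxy)-2-methylpropanoate | C[C@@H](CO[Si](C)(C)C(C)(C)C)C(=O)OC | intermediate
3 | (S)-3-(tert-butyldimethylsilyloxy)-2-methylpropanal | C[C@@H](CO[Si](C)(C)C(C)(C)C)C=O | intermediate
4 | 1-(triphenyl-λ5-phosphanylidene)propan-2-one | CC(=O)C=P(c1ccccc1)(c1ccccc1)c1ccccc1 | starting material
5 | (R,E)-6-(tert-butyldimethylsilyloxy)-5-methylhex-3-en-2-one | C[C@@H](CO[Si](C)(C)C(C)(C)C)/C=C/C(C)=O | intermediate
6 | tert-butyl methyl propanedioate | COC(=O)CC(=O)OC(C)(C)C | starting material
7 | 1-tert-butyl 3-methyl 2-[(2R,3S)-1-(tert-butyldimethylsilyloxy)-2-methyl-5-oxohexan-3-yl]propanedioate (malonate carbon: both epimers) | C[C@@H](CO[Si](C)(C)C(C)(C)C)[C@@H](C(C(=O)OC)C(=O)OC(C)(C)C)CC(C)=O | intermediate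
8 | tert-butyl 6-[(R)-1-(tert-butyldimethylsilyloxy)propan-2-yl]-2,4-dioxocyclohexane-1-carboxylate (ester trans to the arm; drawn as diketone) | C[C@@H](CO[Si](C)(C)C(C)(C)C)[C@@H]1CC(=O)CC(=O)[C@H]1C(=O)OC(C)(C)C | intermediate
9 | tert-butyl 6-[(R)-1-(tert-butyldimethylsilyloxy)propan-2-yl]-2-oxo-4-(trifluoromethylsulfonyloxy)cyclohex-3-ene-1-carboxylate | C[C@@H](CO[Si](C)(C)C(C)(C)C)[C@@H]1CC(OS(=O)(=O)C(F)(F)F)=CC(=O)[C@H]1C(=O)OC(C)(C)C | intermediate
10 | tert-butyl bromoacetate | BrCC(=O)OC(C)(C)C | starting material
11 | (2-tert-butoxy-2-oxoethyl)zinc bromide | Br[Zn]CC(=O)OC(C)(C)C | intermediate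
12 | tert-butyl 4-(2-tert-butoxy-2-oxoethyl)-6-[(R)-1-(tert-butyldimethylsilyloxy)propan-2-yl]-2-oxocyclohex-3-ene-1-carboxylate | C[C@@H](CO[Si](C)(C)C(C)(C)C)[C@@H]1CC(CC(=O)OC(C)(C)C)=CC(=O)[C@H]1C(=O)OC(C)(C)C | intermediate
13 | tert-butyl 4-(2-tert-butoxy-2-oxoethyl)-2-hydroxy-6-[(R)-1-(tert-butyldimethylsilyloxy)propan-2-yl]cyclohex-3-ene-1-carboxylate (hydroxyl cis to the C7 arm; ester trans to both) | C[C@@H](CO[Si](C)(C)C(C)(C)C)[C@@H]1CC(CC(=O)OC(C)(C)C)=C[C@H](O)[C@H]1C(=O)OC(C)(C)C | intermediate
14 | butyl vinyl ether | C=COCCCC | starting material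
15 | C9 vinyl ether of 13 | C[C@@H](CO[Si](C)(C)C(C)(C)C)[C@@H]1CC(CC(=O)OC(C)(C)C)=C[C@H](OC=C)[C@H]1C(=O)OC(C)(C)C | intermediate
16 | tert-butyl 4-(2-tert-butoxy-2-oxoethyl)-4-(2-oxoethyl)-6-[(R)-1-(tert-butyldimethylsilyloxy)propan-2-yl]cyclohex-2-ene-1-carboxylate (2-oxoethyl cis to the C7 arm) | C[C@@H](CO[Si](C)(C)C(C)(C)C)[C@@H]1C[C@@](CC=O)(CC(=O)OC(C)(C)C)C=C[C@H]1C(=O)OC(C)(C)C | intermediate
17 | tert-butyl 7-iodo-2-oxo-3a-(2-oxoethyl)-5-[(R)-1-(tert-butyldimethylsilyloxy)propan-2-yl]octahydro-1-benzofuran-6-carboxylate (cis-fused; iodine trans to the lactone oxygen) | C[C@@H](CO[Si](C)(C)C(C)(C)C)[C@@H]1C[C@@](CC=O)(CC(=O)O2)[C@@H]2[C@H](I)[C@H]1C(=O)OC(C)(C)C | intermediate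
18 | tert-butyl 2-oxo-3a-(2-oxoethyl)-5-[(R)-1-(tert-butyldimethylsilyloxy)propan-2-yl]-2,3,3a,4,5,7a-hexahydro-1-benzofuran-6-carboxylate | C[C@@H](CO[Si](C)(C)C(C)(C)C)[C@@H]1C[C@@](CC=O)(CC(=O)O2)[C@@H]2C=C1C(=O)OC(C)(C)C | intermediate
19 | tert-butyl 3a-ethynyl-2-oxo-5-[(R)-1-(tert-butyldimethylsilyloxy)propan-2-yl]-2,3,3a,4,5,7a-hexahydro-1-benzofuran-6-carboxylate | C[C@@H](CO[Si](C)(C)C(C)(C)C)[C@@H]1C[C@@](C#C)(CC(=O)O2)[C@@H]2C=C1C(=O)OC(C)(C)C | intermediate
20 | allyl bromide | C=CCBr | starting material
21 | tert-butyl 3-allyl-3a-ethynyl-2-oxo-5-[(R)-1-(tert-butyldimethylsilyloxy)propan-2-yl]-2,3,3a,4,5,7a-hexahydro-1-benzofuran-6-carboxylate (allyl cis to ethynyl) | C[C@@H](CO[Si](C)(C)C(C)(C)C)[C@@H]1C[C@@](C#C)([C@H](CC=C)C(=O)O2)[C@@H]2C=C1C(=O)OC(C)(C)C | intermediate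
22 | tert-butyl 3-allyl-3a-ethynyl-5-[(R)-1-hydroxypropan-2-yl]-2-oxo-2,3,3a,4,5,7a-hexahydro-1-benzofuran-6-carboxylate | C[C@@H](CO)[C@@H]1C[C@@](C#C)([C@H](CC=C)C(=O)O2)[C@@H]2C=C1C(=O)OC(C)(C)C | intermediate
23 | tert-butyl 3-allyl-3a-ethynyl-2-oxo-5-(1-oxopropan-2-yl)-2,3,3a,4,5,7a-hexahydro-1-benzofuran-6-carboxylate (arm centre labile, inconsequential) | C[C@@H](C=O)[C@@H]1C[C@@](C#C)([C@H](CC=C)C(=O)O2)[C@@H]2C=C1C(=O)OC(C)(C)C | intermediate
24 | tert-butyl 3-allyl-3a-ethynyl-2-oxo-5-[1-(triisopropylsilyloxy)prop-1-en-2-yl]-2,3,3a,4,5,7a-hexahydro-1-benzofuran-6-carboxylate (precursor of the key step; E/Z mixture) | CC(=CO[Si](C(C)C)(C(C)C)C(C)C)[C@@H]1C[C@@](C#C)([C@H](CC=C)C(=O)O2)[C@@H]2C=C1C(=O)OC(C)(C)C | intermediate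
25 | product of the key step: bicyclo[3.2.1]oct-2-ene with C5 methylene, C6 methyl (endo) and formyl (exo), C2 allyl, C10–O–CO–C2 lactone, C8 tert-butyl ester | C[C@@]1(C=O)[C@@H]2C[C@]([C@@H](O3)C=C2C(=O)OC(C)(C)C)([C@@H](C3=O)CC=C)C1=C | intermediate
26 | tricyclic lactone aldehyde with C4=C5 alkene | C[C@@]1(C=O)[C@@H]2C[C@]3([C@@H](O4)C=C2C(=O)OC(C)(C)C)[C@@H](C4=O)CC=C13 | intermediate
27 | tricyclic lactone with C6 hydroxymethyl and C4=C5 alkene | C[C@@]1(CO)[C@@H]2C[C@]3([C@@H](O4)C=C2C(=O)OC(C)(C)C)[C@@H](C4=O)CC=C13 | intermediate
28 | saturated tricyclic hydroxy lactone (C5–H on the C11 face) | C[C@@]1(CO)[C@@H]2C[C@]3([C@@H](O4)C=C2C(=O)OC(C)(C)C)[C@@H](C4=O)CC[C@@H]13 | intermediate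
29 | tricyclic lactone with C6 CH2OTBS | C[C@@]1(CO[Si](C)(C)C(C)(C)C)[C@@H]2C[C@]3([C@@H](O4)C=C2C(=O)OC(C)(C)C)[C@@H](C4=O)CC[C@@H]13 | intermediate
30 | tricyclic lactol (both anomers) | C[C@@]1(CO[Si](C)(C)C(C)(C)C)[C@@H]2C[C@]3([C@@H](O4)C=C2C(=O)OC(C)(C)C)[C@@H](C4O)CC[C@@H]13 | intermediate
31 | C10 alcohol with C2 (E)-N,N-dimethylhydrazone, C6 CH2OTBS and C8 tert-butyl ester | C[C@@]1(CO[Si](C)(C)C(C)(C)C)[C@@H]2C[C@]3([C@@H](O)C=C2C(=O)OC(C)(C)C)[C@@H](/C=N/N(C)C)CC[C@@H]13 | intermediate
32 | oct-7-yn-1-ol | C#CCCCCCCO | starting material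
33 | tert-butyldimethyl(oct-7-yn-1-yloxy)silane | C#CCCCCCCO[Si](C)(C)C(C)(C)C | intermediate
34 | 8-bromooctanoic acid | OC(=O)CCCCCCCBr | starting material
35 | lithium 8-(tert-butyldimethylsilyloxy)oct-1-yn-1-ide | [Li+].[C-]#CCCCCCCO[Si](C)(C)C(C)(C)C | intermediate
36 | sodium 8-bromooctanoate | [Na+].[O-]C(=O)CCCCCCCBr | intermediate
37 | 16-(tert-butyldimethylsilyloxy)hexadec-9-ynoic acid | OC(=O)CCCCCCCC#CCCCCCCO[Si](C)(C)C(C)(C)C | intermediate
38 | (Z)-16-(tert-butyldimethylsilyloxy)hexadec-9-enoic acid | OC(=O)CCCCCCC/C=C\CCCCCCO[Si](C)(C)C(C)(C)C | intermediate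
39 | (Z)-16-(tert-butyldimethylsilyloxy)hexadec-9-enoic 2,4,6-trichlorobenzoic anhydride | O=C(CCCCCCC/C=C\CCCCCCO[Si](C)(C)C(C)(C)C)OC(=O)c1c(Cl)cc(Cl)cc1Cl | intermediate
40 | fully protected C10 ester (C8 tert-butyl ester, C6 CH2OTBS, chain OTBS, C2 hydrazone) | C[C@@]1(CO[Si](C)(C)C(C)(C)C)[C@@H]2C[C@]3([C@@H](OC(=O)CCCCCCC/C=C\CCCCCCO[Si](C)(C)C(C)(C)C)C=C2C(=O)OC(C)(C)C)[C@@H](/C=N/N(C)C)CC[C@@H]13 | intermediate
41 | target | C[C@@]1(CO)[C@@H]2C[C@]3([C@@H](OC(=O)CCCCCCC/C=C\CCCCCCO)C=C2C(=O)O)[C@@H](C=O)CC[C@@H]13 | target

## Step count and least certain steps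

Total step count: 27. Longest linear sequence: 24 steps (steps 1–22, 26 and 27); the side chain takes steps 23–25.

Step 16 (key step). The most likely failures are loss of the silyl group from the enol ether before the C–C bond forms (trace acid from the silver salt), attack of the allyl alkene on the activated alkyne (enyne cycloisomerisation), or attack through the wrong enol ether rotamer. Fallback, a radical closure of the same bond: setting out from 24, N-bromosuccinimide in THF at −78 °C should give the α-bromo aldehyde F1. Bu3SnH with azobisisobutyronitrile in benzene at 80 °C (slow addition) then generates the tertiary α-formyl radical at C6, which should close 5-exo-dig onto the alkyne; hydrogen transfer to the vinyl radical returns to the route at 25.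

Step 6. The risk is sulfonylation at the C9 oxygen in competition with C1, since the dione enolate is ambident. Fallback, a regioconvergent detour: the regioisomeric C9 enol triflate F2, formed from 8 in the same reaction, is reduced with Pd(OAc)2, PPh3, HCO2H and Et3N to the transposed enone F3 (C1 ketone, C9=C10 alkene). The zinc reagent 11 should add 1,2 to give the tertiary allylic alcohol F4. Oxidative 1,3-transposition with pyridinium chlorochromate (Dauben–Babler type) then returns to the route at 12, so both triflates lead to the same enone.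

Step 9. The risks are base- or heat-induced elimination of the β-alkoxy ester to a dienoate, and a sluggish rearrangement because the reacting conformer needs the C9 oxygen and the C7 arm both pseudo-axial. Fallback, the amide acetal variant, which needs no vinyl ether: setting out from 13, 1,1-dimethoxy-N,N-dimethylethanamine in toluene at 110 °C (Eschenmoser–Claisen) should give the dimethylamide F5 with the same facial transfer. Cp2Zr(H)Cl in THF reduces the tertiary amide to the aldehyde in the presence of the tert-butyl esters, returning to the route at 16.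

Step 11. The risks are incomplete elimination of the alkenyl nonaflate isomer that lacks an anti hydrogen, and base-induced deconjugation of the enoate. Fallback, degradation by one carbon and homologation: setting out from 18, tBuMe2SiOSO2CF3 and Et3N give the silyl enol ether F6. Ozonolysis (O3, CH2Cl2, −78 °C, then Me2S), selective for the electron-rich enol ether over the enoate, gives the neopentyl aldehyde F7. Dimethyl (1-diazo-2-oxopropyl)phosphonate with K2CO3 in MeOH (Ohira–Bestmann) then returns to the route at 19.

Step 12. The risks are approach of allyl bromide from the other face of the lactone enolate, or competing γ-deprotonation of the enoate. Fallback, setting C2 by protonation instead of alkylation: if alkylation of 19 delivers the C2 epimer F8, it is enolised again with LiN(iPr)2 at −78 °C and quenched with 2,6-di-tert-butylphenol. The proton then enters from the face that the electrophile used, which places allyl on the other face and returns to the route at 21. Whichever face is open, one of the two orders gives 21.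

Step 17. The risks are catalyst decomposition before closure onto a methylene flanked by two quaternary carbons, and intermolecular metathesis through the allyl group. Fallback, carbonyl coupling in place of metathesis: setting out from 25, NaBH4 gives the primary alcohol F9 and tBuMe2SiOSO2CF3 with 2,6-lutidine gives its silyl ether F10. Ozonolysis of both the methylene and the allyl alkene (O3, then PPh3) gives the keto aldehyde F11 with a C5 ketone and a C4 aldehyde. Low-valent titanium (TiCl3(DME)1.5, Zn–Cu, DME, reflux; McMurry coupling) should give the cyclopentene F12, and HF·pyridine removes the silyl group to return to the route at 27.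

## Further compounds

F1 | step 16 | α-bromo aldehyde from 24 (C6 bears Br, CH3 and CHO; both C6 epimers) | CC(Br)(C=O)[C@@H]1C[C@@](C#C)([C@H](CC=C)C(=O)O2)[C@@H]2C=C1C(=O)OC(C)(C)C
F2 | step 6 | regioisomeric C9 enol triflate of 8 | C[C@@H](CO[Si](C)(C)C(C)(C)C)[C@@H]1CC(=O)C=C(OS(=O)(=O)C(F)(F)F)[C@H]1C(=O)OC(C)(C)C
F3 | step 6 | tert-butyl 6-[(R)-1-(tert-butyldimethylsilyloxy)propan-2-yl]-4-oxocyclohex-2-ene-1-carboxylate | C[C@@H](CO[Si](C)(C)C(C)(C)C)[C@@H]1CC(=O)C=C[C@H]1C(=O)OC(C)(C)C
F4 | step 6 | tertiary allylic alcohol from 1,2-addition of 11 to F3 (both C1 epimers) | C[C@@H](CO[Si](C)(C)C(C)(C)C)[C@@H]1CC(O)(CC(=O)OC(C)(C)C)C=C[C@H]1C(=O)OC(C)(C)C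
F5 | step 9 | N,N-dimethylamide analogue of 16 (amide arm cis to the C7 arm) | C[C@@H](CO[Si](C)(C)C(C)(C)C)[C@@H]1C[C@@](CC(=O)N(C)C)(CC(=O)OC(C)(C)C)C=C[C@H]1C(=O)OC(C)(C)C
F6 | step 11 | tert-butyldimethylsilyl enol ether of 18 | C[C@@H](CO[Si](C)(C)C(C)(C)C)[C@@H]1C[C@@](C=CO[Si](C)(C)C(C)(C)C)(CC(=O)O2)[C@@H]2C=C1C(=O)OC(C)(C)C
F7 | step 11 | C1 formyl lactone (one carbon shorter than 18) | C[C@@H](CO[Si](C)(C)C(C)(C)C)[C@@H]1C[C@@](C=O)(CC(=O)O2)[C@@H]2C=C1C(=O)OC(C)(C)C
F8 | step 12 | C2 epimer of 21 (allyl trans to ethynyl) | C[C@@H](CO[Si](C)(C)C(C)(C)C)[C@@H]1C[C@@](C#C)([C@@H](CC=C)C(=O)O2)[C@@H]2C=C1C(=O)OC(C)(C)C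
F9 | step 17 | C6 hydroxymethyl analogue of 25 | C[C@@]1(CO)[C@@H]2C[C@]([C@@H](O3)C=C2C(=O)OC(C)(C)C)([C@@H](C3=O)CC=C)C1=C
F10 | step 17 | tert-butyldimethylsilyl ether of F9 | C[C@@]1(CO[Si](C)(C)C(C)(C)C)[C@@H]2C[C@]([C@@H](O3)C=C2C(=O)OC(C)(C)C)([C@@H](C3=O)CC=C)C1=C
F11 | step 17 | keto aldehyde (C5 ketone; C2 bears CH2CHO) | C[C@@]1(CO[Si](C)(C)C(C)(C)C)[C@@H]2C[C@]([C@@H](O3)C=C2C(=O)OC(C)(C)C)([C@@H](C3=O)CC=O)C1=O
F12 | step 17 | tert-butyldimethylsilyl ether of 27 | C[C@@]1(CO[Si](C)(C)C(C)(C)C)[C@@H]2C[C@]3([C@@H](O4)C=C2C(=O)OC(C)(C)C)[C@@H](C4=O)CC=C13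
A1 | alternative 1 | 1'-methyl-5',6'-dihydro-3'H-spiro[[1,3]dioxolane-2,4'-pentalene] (achiral bicyclic cyclopentadiene) | CC1=CCC2=C1CCC23OCCO3
A2 | alternative 1 | tert-butyl 2-diazobut-3-enoate | C=CC(=[N+]=[N-])C(=O)OC(C)(C)C
A3 | alternative 1 | tricyclic diene ester (C8=C9 and C5=C6, C2 ketal) | CC=1[C@@H]2C[C@]3(CC=C2C(=O)OC(C)(C)C)C4(OCCO4)CCC=13
A4 | alternative 2 | ring C methylenecyclopentane with the C7=C8 dienoate on C6 | C[C@@](CO[Si](C)(C)C(C)(C)C)(C=C(C=C)C(=O)OC(C)(C)C)[C@@H]1CC[C@H](C(OC)OC)C1=C
A5 | alternative 2 | bicyclo[2.1.1]hexane fused to ring C, with vinyl and ester on C8 | C[C@@]1(CO[Si](C)(C)C(C)(C)C)[C@@H]2C[C@]3([C@@]2(C=C)C(=O)OC(C)(C)C)[C@@H](C(OC)OC)CC[C@@H]13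
A6 | alternative 3 | diquinane with C10 aldehyde on C1 and β-(phenylsulfonyl)acrylate on C7 | C[C@@]1(CO[Si](C)(C)C(C)(C)C)[C@@H](C(=CS(=O)(=O)c2ccccc2)C(=O)OC(C)(C)C)C[C@]3(C=O)[C@@H](C(OC)OC)CC=C13
A7 | alternative 3 | tricyclic C10 alcohol with C8=C9 enoate and C4=C5 alkene | C[C@@]1(CO[Si](C)(C)C(C)(C)C)[C@@H]2C[C@]3([C@@H](O)C=C2C(=O)OC(C)(C)C)[C@@H](C(OC)OC)CC=C13
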